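Remark on the chemistry: locants follow germacrane numbering (ring C1–C10; C11, C12, C13 = lactone α-carbon, carbonyl, exocyclic methylene; C14 = ester carbon on C10; C15 = methyl on C4). The target 26 is read as 3S,6R,7R,8R,2′R,3′R with 1(10)E and 4Z. The temporary C7 silyloxy centre of 10–17 is carried as both epimers because step 12 erases it.

## The problem

Compound 26 is a ten-membered carbocycle (C1–C10) with two ring-cis olefins: C1=C10, which carries the C14 methyl ester, and C4=C5, which carries C15. It is trans-fused at C6–C7 to an α-methylene-γ-butyrolactone (O–C6–C7–C11(=C13)–C12). The ring holds four stereocentres (C3, C6, C7, C8) and the C8 ester holds two more. C6 can control C7, because a butenolide substituted at C6 is attacked at C7 from the face opposite that substituent, and C7 and C8 arise together if the C7–C8 bond is made by an allylmetal addition. C3 lies across the Z olefin from C6 and has no neighbour that can relay configuration, so C3 and C6 need reagent control. C8 has the configuration opposite to the one a closed allylmetal transition state delivers, so an inversion must be planned. The α-methylene lactone, the glycidic ester, the C2 methylene skipped between C1=C10 and C3, the β,γ-unsaturated C8 aldehyde of any C7–C8 closure, and the Z geometry of C4=C5 will not survive strong base, strong acid or nucleophiles. The enabling feature is the array O–C3–C4(C15)=C5–C6–O: a cis-2-ene-1,4-dioxygen unit that maps atom for atom onto a furan whose ring is O/C3/C4/C5/C6 with the methyl on C4.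

## Retrosynthesis

**C8–O acyl bond and C3 silyl ether (26 ⇐ 25 ⇐ 20 + 24).** The epoxy ester is attached last because it and the α-methylene lactone are the most fragile groups. The bond is cut with inversion: the alcohol 20 is 8S, the expected outcome of an allylchromium ring closure, and acid 24 enters by Mitsunobu displacement. This costs no extra step compared with acylation with retention. The forward reaction must substitute a hindered secondary carbinol without elimination.

**C7–C8 bond and the ten-membered ring (20 ⇐ 19).** Cutting C7–C8 removes the ring, two stereocentres and the exocyclic methylene in one operation. Cuts at C5–C6 or C4=C5 would leave the lactone stereotriad to be built in an open chain. The precursor 19 is acyclic with only C3 and C6 as stereocentres, and its aldehyde α-carbon (C9) is a methylene that cannot epimerise. The forward step asks for an intramolecular allylchromium addition to the butenolide face opposite C5.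

**C13–Br and the C8 aldehyde (19 ⇐ 18 ⇐ 17 ⇐ 16 ⇐ 15).** The aldehyde is released from a dimethyl acetal only after the bromide is in place. The bromomethyl butenolide 18 comes from the β-hydroxy-α-methylene lactone 17 by allylic transposition, so the butenolide geometry is fixed by the ring and no olefin geometry has to be controlled. Two silyl ethers of different lability (triethylsilyl at C7, tert-butyldimethylsilyl at C3) give the order of events.

**Lactone C6–O–C12 and the C3–H and C6–H bonds (15 ⇐ 14 ⇐ 13).** Both carbinols are taken back to the ketones of enedione 13 and set by one oxazaborolidine catalyst. This works only if each ketone has one alkenyl and one sp3 neighbour: C3 has C4 (alkenyl) and C2, C6 has C5 (alkenyl) and C7. The side arms are chosen to meet that condition. The C12 ester is a trifluoroethyl ester so that diol 14 lactonises without acid, which would otherwise let the C3 hydroxyl exchange into the C8 acetal.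

**C3=O and C6=O (13 ⇐ 11), the key step.** The cis-enedione is the oxidised form of furan 11. Against an olefination or an alkyne semireduction, the furan fixes the Z geometry by being a ring, carries the olefin inertly through five earlier steps and gives both carbonyls in one oxidation. The forward reaction must be selective for the furan over two acrylates and must not isomerise the product.

**C7–C11 (11 ⇐ 10 ⇐ 8 + 9).** A Morita–Baylis–Hillman reaction of aldehyde 8 with acrylate 9 gives the arm as C7H(O)–C11(=C13H2)–C12. A Z-configured 2-(silyloxymethyl)propenoate arm was considered and set aside. It would flank the C6 ketone with two trisubstituted alkenyl groups that no oxazaborolidine distinguishes reliably, it needs a Z-selective olefination with a phosphonate prone to β-elimination, and its cis-acylacrylate isomerises easily. The allylic isomer has no geometry and makes C7 a saturated, small neighbour of C6.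

**C6–C7 (8 ⇐ 7).** The formyl carbon C7 is placed on the only free furan α-position by electrophilic formylation. Lithiation is excluded by the ester.

**C1=C10 and the C3 side arm (7 ⇐ 6 + 3; 6 ⇐ 5 ⇐ 4; 3 ⇐ 1 + 2).** A Horner–Wadsworth–Emmons reaction joins furylacetaldehyde 6 to phosphonate 3, which already carries C8 as an acetal. Aldehyde 6 is the one-carbon homologue of commercial 4 through enol ether 5, and 3 is the alkylation product of 1 with 2. The E geometry places the ester trans to C2, as in 26.

**Epoxy acid (24 ⇐ 23 ⇐ 22 ⇐ 21).** The acid is reached from angelic acid 21 through allylic alcohol 22, whose hydroxyl directs an asymmetric epoxidation. Epoxidising the acid itself would give a racemate.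

## Roads not taken

**Alternative 1:** The cut is C6–C7, made as a ring contraction. In the 13-membered ether A2, C6 carries a tributylstannyl group and is joined through oxygen to C13 of a C7=C11 allyl unit. n-BuLi effects tin–lithium exchange, and the α-alkoxy carbanion undergoes a [2,3]-Wittig shift that forms C6–C7, breaks O–C13 and gives the ten-membered carbinol A1 with the C11=C13 methylene in place.
- Merits: the larger ring is easier to close, one concerted step sets C6 and C7 together, and the C8 oxygen of A1 already has the configuration of 26. At C8 this is better than the chosen plan, which needs an inversion.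
- Weak points: the organolithium step forbids esters, so C12 and C14 travel as silyl ethers and three oxidation-state adjustments follow on a triene. A2 needs a configurationally defined α-alkoxystannane and a separately built Z olefin. [1,2]-Shift and transannular proton transfer compete in medium rings.
- Comparison: the chosen plan keeps C12 and C14 at the ester level throughout and takes the Z olefin and both carbinols from one aromatic ring. It is several steps shorter after ring formation and pays for this with the Mitsunobu inversion.

**Alternative 2:** The cut is C5–C6. The acyclic iodo aldehyde A4 is closed by a NiCl2-catalysed, CrCl2-mediated alkenyl addition; the C6 alkoxide then lactonises onto the C12 ester to give A3.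
- Merits: alkenylchromium additions tolerate every group present and keep the Z geometry of the iodide. C7 and C8 are set beforehand in an open chain with C8 in the correct configuration, and ring and lactone form in one flask. In precedent for the ring closure and in directness at C8 this road is as good as or better than the chosen one.
- Weak points: the C6 aldehyde of A4 has an α-carbon (C7) that is also allylic to the acrylate, so it epimerises and isomerises easily. The C6 configuration depends on substrate control inside a forming ten-membered ring. The Z trisubstituted alkenyl iodide next to the C3 carbinol needs its own stereoselective synthesis.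
- Comparison: the chosen plan sets C6 with a catalyst, has a methylene α to its aldehyde and gets the Z olefin without an olefination.

**Alternative 3:** The cut is C4=C5. In the bis-alkoxysilane A6 a diisopropylsilylene links the C6 and C3 carbinols. The second-generation Grubbs catalyst RuCl2(H2IMes)(PCy3)(=CHPh) joins the C5 vinyl and C4 isopropenyl groups to give the seven-membered dioxasilepine A5.
- Merits: the ring enforces the Z geometry, conditions are neutral, and C3 and C6 are each made by an independent asymmetric reaction. That is better stereochemical insurance than one catalyst serving two ketones.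
- Weak points: the metathesis must form a trisubstituted olefin between two oxygenated carbons while two acrylates compete for the catalyst. Two enantioselective fragment syntheses and a tether to install and remove add steps. The Z-configured acrylate arm of A5 brings back the isomerisation and C6-discrimination problems.
- Comparison: after removal of silicon A5 is the same kind of Z-enediol that the furan route reaches by one oxidation and one reduction of an achiral aromatic compound. The chosen plan answers the stereochemical advantage by giving both ketones a saturated small neighbour.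

Key step: step 8

## Route

Step 1
Reactants: 1 methyl (diethoxyphosphoryl)acetate; 2 2-bromo-1,1-dimethoxyethane
Product: 3 methyl 2-(diethoxyphosphoryl)-4,4-dimethoxybutanoate (racemic)
Conditions: NaH, NaI (cat.), DMF, 0 °C then 90 °C
Reagents that add atoms: none
Why: Enolate C-alkylation of a phosphonoacetate, the same reaction type as malonate alkylation with bromoacetals; iodide catalysis and heat compensate for the sluggish electrophile.

Step 2
Reactants: 4 3-methylfuran-2-carbaldehyde
Product: 5 2-(2-methoxyethenyl)-3-methylfuran (E/Z mixture)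
Conditions: Ph3P(CH2OMe)Cl, KOtBu, THF, 0 °C → rt
Reagents that add atoms: (methoxymethyl)triphenylphosphonium chloride, COC[P+](c1ccccc1)(c1ccccc1)c1ccccc1.[Cl-]
Why: Wittig methoxymethylenation adds C1 as an enol ether; the olefin geometry is irrelevant because the next step hydrolyses it.

Step 3
Reactants: 5 2-(2-methoxyethenyl)-3-methylfuran
Product: 6 (3-methylfuran-2-yl)acetaldehyde
Conditions: 1 M aq. HCl, THF, 0 °C; crude product used at once
Reagents that add atoms: water, O
Why: Enol ether hydrolysis (β-protonation, hydration of the oxocarbenium ion, loss of methanol); brief cold dilute acid spares the furan, and the labile arylacetaldehyde is not stored.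

Step 4
Reactants: 6 (3-methylfuran-2-yl)acetaldehyde; 3 methyl 2-(diethoxyphosphoryl)-4,4-dimethoxybutanoate
Product: 7 methyl (2E)-2-(2,2-dimethoxyethyl)-4-(3-methylfuran-2-yl)but-2-enoate
Conditions: LiCl, DBU, MeCN, 0 °C
Reagents that add atoms: none
Why: Horner–Wadsworth–Emmons olefination under Masamune–Roush conditions; the mild amine base with lithium chelation suits the enolisable aldehyde and the skipped C2 methylene, and the α-substituted diethyl phosphonate should favour the E enoate with the ester trans to C2.

Step 5
Reactants: 7 methyl (2E)-2-(2,2-dimethoxyethyl)-4-(3-methylfuran-2-yl)but-2-enoate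
Product: 8 methyl (2E)-2-(2,2-dimethoxyethyl)-4-(5-formyl-3-methylfuran-2-yl)but-2-enoate
Conditions: POCl3, DMF, 0 °C; then cold aq. NaOAc
Reagents that add atoms: N,N-dimethylformamide, CN(C)C=O; water, O
Why: Vilsmeier–Haack formylation at the only free α-position of the electron-rich 2,3-dialkylfuran; low temperature and a buffered quench keep the dimethyl acetal and the acrylate intact.

Step 6
Reactants: 8 methyl (2E)-2-(2,2-dimethoxyethyl)-4-(5-formyl-3-methylfuran-2-yl)but-2-enoate; 9 2,2,2-trifluoroethyl prop-2-enoate
Product: 10 2,2,2-trifluoroethyl 2-[(5-{(2E)-5,5-dimethoxy-3-(methoxycarbonyl)pent-2-en-1-yl}-4-methylfuran-2-yl)(hydroxy)methyl]prop-2-enoate (racemic at C7)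
Conditions: DABCO, CF3CH2OH/THF, rt
Reagents that add atoms: none
Why: Morita–Baylis–Hillman reaction: the DABCO–acrylate zwitterion adds to the furfural-type aldehyde and eliminates the amine, forming C7–C11. The trifluoroethyl ester speeds the addition and later lactonises without acid; the C7 centre is temporary.

Step 7
Reactants: 10 the Morita–Baylis–Hillman alcohol
Product: 11 2,2,2-trifluoroethyl 2-[(5-{(2E)-5,5-dimethoxy-3-(methoxycarbonyl)pent-2-en-1-yl}-4-methylfuran-2-yl)(triethylsilyloxy)methyl]prop-2-enoate (racemic at C7)
Conditions: TESOTf, 2,6-lutidine, CH2Cl2, −78 °C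
Reagents that add atoms: triethylsilyl trifluoromethanesulfonate, CC[Si](CC)(CC)OS(=O)(=O)C(F)(F)F
Why: Silylation of a secondary alcohol with a non-nucleophilic base; the ether prevents ring expansion of the furyl carbinol in step 8 and is the most labile silyl group of the route.

Step 8
Reactants: 11 the 2,3,5-trisubstituted furan carrying both acrylate arms
Product: 13 1-methyl 11-(2,2,2-trifluoroethyl) (2E,6Z)-2-(2,2-dimethoxyethyl)-6-methyl-10-methylidene-5,8-dioxo-9-(triethylsilyloxy)undeca-2,6-dienedioate (acyclic Z-enedione with ketones at C3 and C6; racemic at C7), via bromo hemiketal 12 (not isolated)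
Conditions: NBS, NaHCO3, acetone/H2O, −15 °C, dark
Reagents that add atoms: water, O
Why: Electrophilic bromine adds to the furan α-carbon C3, where the cation is stabilised by the ring oxygen and the methyl-bearing C4, and water adds to C6 to give the 2-bromo-5-hydroxy-2,5-dihydrofuran 12. Loss of HBr, taken up by NaHCO3, opens the ring; the former ring oxygen becomes the C3 carbonyl oxygen and the water oxygen the C6 carbonyl oxygen. The closest known reaction type is the oxidative ring opening of 2,5-dialkylfurans to cis-2-ene-1,4-diones with NBS in buffered aqueous acetone. No ring closes and no stereocentre is formed; the Z geometry of C4=C5 is that of the former ring bond. The step needs chemoselectivity for the furan, which the two electron-poor acrylates secure, and ionic conditions in the dark keep bromine off the C2 methylene. The C7 silyl ether prevents the Achmatowicz ring expansion that a free hydroxyl would cause. Bicarbonate and low temperature suppress cis-to-trans isomerisation and aldol cyclisation through the acidic C2 methylene, and 13 is reduced at once.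

Step 9
Reactants: 13 the Z-enedione
Product: 15 methyl (2E,5S,6Z)-2-(2,2-dimethoxyethyl)-5-hydroxy-6-methyl-7-[(2R,3RS)-4-methylidene-5-oxo-3-(triethylsilyloxy)oxolan-2-yl]hepta-2,6-dienoate, via diol ester 14 (not isolated)
Conditions: (R)-2-methyl-CBS-oxazaborolidine (0.4 equiv), catecholborane, toluene, −78 → −40 °C; MeOH; then toluene, 40 °C
Reagents that add atoms: none
Why: Corey–Bakshi–Shibata reduction: at each ketone the ring-derived alkenyl group (C4 at C3, C5 at C6) is the large substituent and the sp3 carbon (C2, C7) the small one, so the (R)-catalyst should give 3S and 6R, as known for α-substituted enones and for α′-silyloxy enones under reagent control. Both carbonyls are reduced before work-up so that no γ-hydroxy enone can close to a hemiketal and revert to a furan. The γ-hydroxy trifluoroethyl ester 14 then lactonises through C6–O without acid, giving the two C7 epimers of 15.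

Step 10
Reactants: 15 the C3 alcohol lactone
Product: 16 methyl (2E,5S,6Z)-5-(tert-butyldimethylsilyloxy)-2-(2,2-dimethoxyethyl)-6-methyl-7-[(2R,3RS)-4-methylidene-5-oxo-3-(triethylsilyloxy)oxolan-2-yl]hepta-2,6-dienoate
Conditions: TBSOTf, 2,6-lutidine, CH2Cl2, −78 °C
Reagents that add atoms: tert-butyldimethylsilyl trifluoromethanesulfonate, CC(C)(C)[Si](C)(C)OS(=O)(=O)C(F)(F)F
Why: Silylation of the only free hydroxyl (C3); this ether stays until the last step and keeps C3 out of the bromination, the allylchromium step and the Mitsunobu reaction.

Step 11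
Reactants: 16 the bis-silyl ether
Product: 17 methyl (2E,5S,6Z)-5-(tert-butyldimethylsilyloxy)-2-(2,2-dimethoxyethyl)-7-[(2R,3RS)-3-hydroxy-4-methylidene-5-oxooxolan-2-yl]-6-methylhepta-2,6-dienoate
Conditions: PPTS, MeOH, 0 °C
Reagents that add atoms: none
Why: Acid-catalysed methanolysis removes the secondary triethylsilyl ether much faster than the secondary tert-butyldimethylsilyl ether; in methanol the dimethyl acetal can only exchange with itself.

Step 12
Reactants: 17 the β-hydroxy-α-methylene lactone
Product: 18 methyl (2E,5S,6Z)-7-[(2R)-4-(bromomethyl)-5-oxo-2,5-dihydrofuran-2-yl]-5-(tert-butyldimethylsilyloxy)-2-(2,2-dimethoxyethyl)-6-methylhepta-2,6-dienoate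
Conditions: NBS, Me2S, CH2Cl2, −20 → 0 °C
Reagents that add atoms: N-bromosuccinimide, O=C1CCC(=O)N1Br
Why: Corey–Kim activation of a Morita–Baylis–Hillman-type alcohol followed by SN2′ attack of bromide at C13, the standard allylic transposition of such adducts. Both C7 epimers converge on one butenolide whose C7=C11 geometry is fixed by the ring, and C6 is untouched. The conditions are free of base, which the now acidic C6–H requires.

Step 13
Reactants: 18 the bromomethyl butenolide acetal
Product: 19 methyl (2E,5S,6Z)-7-[(2R)-4-(bromomethyl)-5-oxo-2,5-dihydrofuran-2-yl]-5-(tert-butyldimethylsilyloxy)-6-methyl-2-(2-oxoethyl)hepta-2,6-dienoate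
Conditions: TFA/H2O (1:1), CHCl3, 0 °C; crude product used at once
Reagents that add atoms: water, O
Why: Acetal hydrolysis under brief cold two-phase acid, which leaves the secondary silyl ether and the allylic bromide intact; the β,γ-unsaturated aldehyde is taken on without purification to avoid migration of C1=C10.

Step 14
Reactants: 19 the bromo aldehyde
Product: 20 (3S,6R,7R,8S)-3-(tert-butyldimethylsilyloxy)-8-hydroxygermacra-1(10)E,4Z,11(13)-trien-12,6-olid-14-oic acid methyl ester
Conditions: CrCl2, THF, rt, slow addition to 0.003 M
Reagents that add atoms: none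
Why: Intramolecular Nozaki–Hiyama–Kishi-type allylation: CrCl2 converts the allylic bromide into an allylchromium species that adds through C7 to the aldehyde, closing the ring and moving the olefin to C11=C13. C7 is set by attack on the butenolide face opposite the C5 substituent at C6, giving the trans-fused lactone (7R). C8 is set by a closed chair transition state with chromium bridging O8 and C13 and C9 anti to C11, which should give 8S, as in intermolecular additions of γ-substituted 3-(bromomethyl)butenolides.

Step 15
Reactants: 21 angelic acid, (2Z)-2-methylbut-2-enoic acid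
Product: 22 (2Z)-2-methylbut-2-en-1-ol
Conditions: LiAlH4, Et2O, 0 °C
Reagents that add atoms: none
Why: Hydride reduction of an α,β-unsaturated acid to the allylic alcohol; the cold, non-acidic conditions should preserve the Z geometry.

Step 16
Reactants: 22 (2Z)-2-methylbut-2-en-1-ol
Product: 23 [(2S,3R)-2,3-dimethyloxiran-2-yl]methanol
Conditions: Ti(OiPr)4 (cat.), L-(+)-diethyl tartrate, t-BuOOH, 4 Å MS, CH2Cl2, −20 °C
Reagents that add atoms: tert-butyl hydroperoxide, CC(C)(C)OO
Why: Sharpless asymmetric epoxidation; the L-(+)-tartrate complex delivers oxygen to the same olefin face as with geraniol and nerol, which corresponds to 2S,3R here, and the syn addition keeps the Z substituent pattern.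

Step 17
Reactants: 23 [(2S,3R)-2,3-dimethyloxiran-2-yl]methanol
Product: 24 (2R,3R)-2,3-dimethyloxirane-2-carboxylic acid
Conditions: RuCl3 (cat.), NaIO4, CCl4/MeCN/H2O, rt
Reagents that add atoms: sodium periodate, [Na+].[O-]I(=O)(=O)=O; water, O
Why: Ruthenium tetroxide oxidation of a primary epoxy alcohol to the glycidic acid, a standard follow-up to the Sharpless epoxidation; no stereocentre is touched and the descriptor at C2 changes only because the priorities change.

Step 18
Reactants: 20 the 8S alcohol; 24 (2R,3R)-2,3-dimethyloxirane-2-carboxylic acid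
Product: 25 (3S,6R,7R,8R)-3-(tert-butyldimethylsilyloxy)-8-[(2R,3R)-2,3-dimethyloxirane-2-carbonyloxy]germacra-1(10)E,4Z,11(13)-trien-12,6-olid-14-oic acid methyl ester
Conditions: PPh3, DIAD (premixed), toluene, 0 °C → rt
Reagents that add atoms: none
Why: Mitsunobu esterification: the carboxylate displaces the C8 oxyphosphonium group by SN2, inverting C8 from S to R, under neutral conditions that spare the epoxide and the α-methylene lactone.

Step 19
Reactants: 25 the silyl-protected ester
Product: 26 (3S,6R,7R,8R)-8-[(2R,3R)-2,3-dimethyloxirane-2-carbonyloxy]-3-hydroxygermacra-1(10)E,4Z,11(13)-trien-12,6-olid-14-oic acid methyl ester (CNP0143679.1)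
Conditions: HF·pyridine, pyridine, THF, 0 °C → rt
Reagents that add atoms: none
Why: Fluoride-mediated cleavage of the allylic silyl ether under buffered, weakly acidic conditions; the glycidic ester is deactivated towards opening and no base is present to add to the α-methylene lactone.

## Compound list

1 | methyl (diethoxyphosphoryl)acetate | CCOP(=O)(CC(=O)OC)OCC | starting material
2 | 2-bromo-1,1-dimethoxyethane | COC(CBr)OC | starting material
3 | methyl 2-(diethoxyphosphoryl)-4,4-dimethoxybutanoate (racemic) | CCOP(=O)(OCC)C(CC(OC)OC)C(=O)OC | intermediate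
4 | 3-methylfuran-2-carbaldehyde | Cc1ccoc1C=O | starting material
5 | 2-(2-methoxyethenyl)-3-methylfuran (E/Z mixture) | COC=Cc1occc1C | intermediate
6 | (3-methylfuran-2-yl)acetaldehyde | Cc1ccoc1CC=O | intermediate
7 | methyl (2E)-2-(2,2-dimethoxyethyl)-4-(3-methylfuran-2-yl)but-2-enoate | Cc1ccoc1C/C=C(/C(=O)OC)CC(OC)OC | intermediate
8 | methyl (2E)-2-(2,2-dimethoxyethyl)-4-(5-formyl-3-methylfuran-2-yl)but-2-enoate | Cc1cc(C=O)oc1C/C=C(/C(=O)OC)CC(OC)OC | intermediate
9 | 2,2,2-trifluoroethyl prop-2-enoate | C=CC(=O)OCC(F)(F)F | starting material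
10 | 2,2,2-trifluoroethyl 2-[(5-{(2E)-5,5-dimethoxy-3-(methoxycarbonyl)pent-2-en-1-yl}-4-methylfuran-2-yl)(hydroxy)methyl]prop-2-enoate (racemic at C7) | Cc1cc(C(O)C(=C)C(=O)OCC(F)(F)F)oc1C/C=C(/C(=O)OC)CC(OC)OC | intermediate
11 | triethylsilyl ether of 10, the furan precursor of the key step (racemic at C7) | Cc1cc(C(O[Si](CC)(CC)CC)C(=C)C(=O)OCC(F)(F)F)oc1C/C=C(/C(=O)OC)CC(OC)OC | intermediate
12 | 2-bromo-5-hydroxy-2,5-dihydrofuran from 11 (Br on C3, OH on C6; stereoisomer mixture) | CC1=CC(O)(C(O[Si](CC)(CC)CC)C(=C)C(=O)OCC(F)(F)F)OC1(Br)C/C=C(/C(=O)OC)CC(OC)OC | intermediate (not isolated)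
13 | 1-methyl 11-(2,2,2-trifluoroethyl) (2E,6Z)-2-(2,2-dimethoxyethyl)-6-methyl-10-methylidene-5,8-dioxo-9-(triethylsilyloxy)undeca-2,6-dienedioate (racemic at C7) | O=C(/C=C(/C)C(=O)C/C=C(/C(=O)OC)CC(OC)OC)C(O[Si](CC)(CC)CC)C(=C)C(=O)OCC(F)(F)F | intermediate
14 | 1-methyl 11-(2,2,2-trifluoroethyl) (2E,5S,6Z,8R,9RS)-2-(2,2-dimethoxyethyl)-5,8-dihydroxy-6-methyl-10-methylidene-9-(triethylsilyloxy)undeca-2,6-dienedioate (3S,6R in target numbering) | FC(F)(F)COC(=O)C(=C)C(O[Si](CC)(CC)CC)[C@H](O)/C=C(/C)[C@@H](O)C/C=C(/C(=O)OC)CC(OC)OC | intermediate (not isolated)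
15 | methyl (2E,5S,6Z)-2-(2,2-dimethoxyethyl)-5-hydroxy-6-methyl-7-[(2R,3RS)-4-methylidene-5-oxo-3-(triethylsilyloxy)oxolan-2-yl]hepta-2,6-dienoate (both C7 epimers) | C=C1C(=O)O[C@H](/C=C(/C)[C@@H](O)C/C=C(/C(=O)OC)CC(OC)OC)C1O[Si](CC)(CC)CC | intermediate
16 | methyl (2E,5S,6Z)-5-(tert-butyldimethylsilyloxy)-2-(2,2-dimethoxyethyl)-6-methyl-7-[(2R,3RS)-4-methylidene-5-oxo-3-(triethylsilyloxy)oxolan-2-yl]hepta-2,6-dienoate | C=C1C(=O)O[C@H](/C=C(/C)[C@@H](O[Si](C)(C)C(C)(C)C)C/C=C(/C(=O)OC)CC(OC)OC)C1O[Si](CC)(CC)CC | intermediate
17 | methyl (2E,5S,6Z)-5-(tert-butyldimethylsilyloxy)-2-(2,2-dimethoxyethyl)-7-[(2R,3RS)-3-hydroxy-4-methylidene-5-oxooxolan-2-yl]-6-methylhepta-2,6-dienoate | C=C1C(=O)O[C@H](/C=C(/C)[C@@H](O[Si](C)(C)C(C)(C)C)C/C=C(/C(=O)OC)CC(OC)OC)C1O | intermediate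
18 | methyl (2E,5S,6Z)-7-[(2R)-4-(bromomethyl)-5-oxo-2,5-dihydrofuran-2-yl]-5-(tert-butyldimethylsilyloxy)-2-(2,2-dimethoxyethyl)-6-methylhepta-2,6-dienoate | BrCC1=C[C@@H](/C=C(/C)[C@@H](O[Si](C)(C)C(C)(C)C)C/C=C(/C(=O)OC)CC(OC)OC)OC1=O | intermediate
19 | methyl (2E,5S,6Z)-7-[(2R)-4-(bromomethyl)-5-oxo-2,5-dihydrofuran-2-yl]-5-(tert-butyldimethylsilyloxy)-6-methyl-2-(2-oxoethyl)hepta-2,6-dienoate | BrCC1=C[C@@H](/C=C(/C)[C@@H](O[Si](C)(C)C(C)(C)C)C/C=C(/C(=O)OC)CC=O)OC1=O | intermediate
20 | (3S,6R,7R,8S)-3-(tert-butyldimethylsilyloxy)-8-hydroxygermacra-1(10)E,4Z,11(13)-trien-12,6-olid-14-oic acid methyl ester | C=C1C(=O)O[C@@H]2/C=C(/C)[C@@H](O[Si](C)(C)C(C)(C)C)C/C=C(/C(=O)OC)C[C@H](O)[C@@H]12 | intermediate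
21 | angelic acid, (2Z)-2-methylbut-2-enoic acid | C/C=C(/C)C(=O)O | starting material
22 | (2Z)-2-methylbut-2-en-1-ol | C/C=C(/C)CO | intermediate
23 | [(2S,3R)-2,3-dimethyloxiran-2-yl]methanol | OC[C@]1(C)O[C@@H]1C | intermediate
24 | (2R,3R)-2,3-dimethyloxirane-2-carboxylic acid | OC(=O)[C@]1(C)O[C@@H]1C | intermediate
25 | (3S,6R,7R,8R)-3-(tert-butyldimethylsilyloxy)-8-[(2R,3R)-2,3-dimethyloxirane-2-carbonyloxy]germacra-1(10)E,4Z,11(13)-trien-12,6-olid-14-oic acid methyl ester | C=C1C(=O)O[C@@H]2/C=C(/C)[C@@H](O[Si](C)(C)C(C)(C)C)C/C=C(/C(=O)OC)C[C@@H](OC(=O)[C@]3(C)O[C@@H]3C)[C@@H]12 | intermediate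
26 | (3S,6R,7R,8R)-8-[(2R,3R)-2,3-dimethyloxirane-2-carbonyloxy]-3-hydroxygermacra-1(10)E,4Z,11(13)-trien-12,6-olid-14-oic acid methyl ester | C=C1C(=O)O[C@@H]2/C=C(/C)[C@@H](O)C/C=C(/C(=O)OC)C[C@@H](OC(=O)[C@]3(C)O[C@@H]3C)[C@@H]12 | target

## Step count and least certain steps

Total step count: 19 (15 in the main line, 1 for phosphonate 3, 3 for acid 24). Longest linear sequence: 15 steps (steps 2–14, 18 and 19, from 4).

**Step 8 (key step).** The most likely failures are cis-to-trans isomerisation of the enedione by traces of HBr or bromine radicals, and aldol cyclisation through enolisation of the C2 methylene, which is acidified by the C3 ketone and the C1=C10 ester. Fallback, setting out from 11 and coming back at 13: photooxygenation with singlet oxygen (O2, 5,10,15,20-tetraphenylporphyrin, visible light, CH2Cl2, −78 °C) gives the 2,5-endoperoxide of the furan F1 by [4+2] addition, and dimethyl sulfide reduces the O–O bond to release 13. This route generates no acid or halogen.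

**Step 14.** Oligomerisation or reductive loss of the allylic bromide may outrun closure of the strained ring. The ring constraint may also override the chair preference, giving the other C8 epimer or the cis-fused lactone. Fallback, setting out from 18 and coming back at 25, using an open transition state: stannylation of 18 with (Bu3Sn)2 and Pd2(dba)3 (zerovalent palladium) gives the allylstannane acetal F2. Acetal hydrolysis as in step 13 gives the stannyl aldehyde F3. BF3·OEt2 in CH2Cl2 at −78 °C under high dilution then closes the ring through an antiperiplanar transition state, which is expected to favour the 8R alcohol F4. F4 is esterified with 24 with retention (2,4,6-trichlorobenzoyl chloride, Et3N, DMAP, toluene) to give 25. The same esterification serves if step 14 itself delivers F4.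

**Step 18.** Elimination of the activated C8 oxygen towards C9 or C7, both of which carry allylic hydrogens, may compete with substitution by the bulky glycidic carboxylate at a carbinol flanked by the ring fusion. Fallback, setting out from 20 and coming back at 25, separating inversion from acylation: Mitsunobu reaction with formic acid, a small and more acidic nucleophile, gives the inverted formate F5. KHCO3 in MeOH at 0 °C cleaves it to the 8R alcohol F4, which is esterified with 24 with retention as above.

**Step 9.** Half of the material has a C7 configuration whose Felkin–Anh preference opposes the catalyst at C6, so facial selectivity at C6 may be eroded for that half. Incomplete reduction would let a γ-hydroxy enone cyclise and dehydrate back to a furan. Fallback, setting out from 8 and coming back at 15, adding substrate control to reagent control: an α-isocupreine-catalysed Morita–Baylis–Hillman reaction of 8 with 1,1,1,3,3,3-hexafluoropropan-2-yl acrylate gives the (7R)-adduct F6. Silylation as in step 7 gives the silyl ether F7, and ring opening as in step 8 gives the (7R)-enedione F8. In F8 the silyloxy group anti to the incoming hydride favours the same 6R face as the (R)-catalyst. Reduction as in step 9 returns to 15 as its (6R,7R) epimer alone.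

**Step 13.** Acid-induced migration of C1=C10 into conjugation with the new aldehyde, and partial loss of the C3 silyl ether, are likely while the allylic bromide limits the choice of conditions. Fallback, setting out from 17 and coming back at 19, reversing the order of events: the acetal of 17 is hydrolysed first (aqueous TFA, 0 °C) to the hydroxy aldehyde F9, whose lactone has no bromide. The Corey–Kim transposition of step 12 is then run on F9 under neutral conditions to give 19, which goes straight into step 14.

## Further compounds

F1 | step 8 | 2,5-endoperoxide of furan 11 (2,3,7-trioxabicyclo[2.2.1]hept-5-ene; stereoisomer mixture) | CC1=CC2(C(O[Si](CC)(CC)CC)C(=C)C(=O)OCC(F)(F)F)OOC1(C/C=C(/C(=O)OC)CC(OC)OC)O2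
F2 | step 14 | methyl (2E,5S,6Z)-5-(tert-butyldimethylsilyloxy)-2-(2,2-dimethoxyethyl)-6-methyl-7-{(2R)-5-oxo-4-[(tributylstannyl)methyl]-2,5-dihydrofuran-2-yl}hepta-2,6-dienoate | CCCC[Sn](CCCC)(CCCC)CC1=C[C@@H](/C=C(/C)[C@@H](O[Si](C)(C)C(C)(C)C)C/C=C(/C(=O)OC)CC(OC)OC)OC1=O
F3 | step 14 | methyl (2E,5S,6Z)-5-(tert-butyldimethylsilyloxy)-6-methyl-2-(2-oxoethyl)-7-{(2R)-5-oxo-4-[(tributylstannyl)methyl]-2,5-dihydrofuran-2-yl}hepta-2,6-dienoate | CCCC[Sn](CCCC)(CCCC)CC1=C[C@@H](/C=C(/C)[C@@H](O[Si](C)(C)C(C)(C)C)C/C=C(/C(=O)OC)CC=O)OC1=O
F4 | step 14 | (3S,6R,7R,8R)-3-(tert-butyldimethylsilyloxy)-8-hydroxygermacra-1(10)E,4Z,11(13)-trien-12,6-olid-14-oic acid methyl ester | C=C1C(=O)O[C@@H]2/C=C(/C)[C@@H](O[Si](C)(C)C(C)(C)C)C/C=C(/C(=O)OC)C[C@@H](O)[C@@H]12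
F5 | step 18 | (3S,6R,7R,8R)-3-(tert-butyldimethylsilyloxy)-8-(formyloxy)germacra-1(10)E,4Z,11(13)-trien-12,6-olid-14-oic acid methyl ester | C=C1C(=O)O[C@@H]2/C=C(/C)[C@@H](O[Si](C)(C)C(C)(C)C)C/C=C(/C(=O)OC)C[C@@H](OC=O)[C@@H]12
F6 | step 9 | 1,1,1,3,3,3-hexafluoropropan-2-yl 2-[(R)-(5-{(2E)-5,5-dimethoxy-3-(methoxycarbonyl)pent-2-en-1-yl}-4-methylfuran-2-yl)(hydroxy)methyl]prop-2-enoate | Cc1cc([C@H](O)C(=C)C(=O)OC(C(F)(F)F)C(F)(F)F)oc1C/C=C(/C(=O)OC)CC(OC)OC
F7 | step 9 | triethylsilyl ether of F6 (7R) | Cc1cc([C@H](O[Si](CC)(CC)CC)C(=C)C(=O)OC(C(F)(F)F)C(F)(F)F)oc1C/C=C(/C(=O)OC)CC(OC)OC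
F8 | step 9 | (7R)-Z-enedione, hexafluoropropan-2-yl ester analogue of 13 | O=C(/C=C(/C)C(=O)C/C=C(/C(=O)OC)CC(OC)OC)[C@H](O[Si](CC)(CC)CC)C(=C)C(=O)OC(C(F)(F)F)C(F)(F)F
F9 | step 13 | methyl (2E,5S,6Z)-5-(tert-butyldimethylsilyloxy)-7-[(2R,3RS)-3-hydroxy-4-methylidene-5-oxooxolan-2-yl]-6-methyl-2-(2-oxoethyl)hepta-2,6-dienoate | C=C1C(=O)O[C@H](/C=C(/C)[C@@H](O[Si](C)(C)C(C)(C)C)C/C=C(/C(=O)OC)CC=O)C1O
A1 | alternative 1 | ten-membered C6 carbinol with C11=C13 methylene, C8 p-methoxybenzyl ether, three silyl ethers | O[C@@H]1/C=C(/C)[C@@H](O[Si](C)(C)C(C)(C)C)C/C=C(/CO[Si](C)(C)C(C)(C)C)C[C@@H](OCc2ccc(OC)cc2)[C@H]1C(=C)CO[Si](C)(C)C(C)(C)C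
A2 | alternative 1 | 13-membered C6–O–C13 ether with tributylstannyl group at C6 | CCCC[Sn](CCCC)(CCCC)[C@@H]1/C=C(/C)[C@@H](O[Si](C)(C)C(C)(C)C)C/C=C(/CO[Si](C)(C)C(C)(C)C)C[C@@H](OCc2ccc(OC)cc2)/C=C(/CO[Si](C)(C)C(C)(C)C)CO1
A3 | alternative 2 | ten-membered α-methylene lactone, C8 p-methoxybenzyl ether, C3 silyl ether | C=C1C(=O)O[C@@H]2/C=C(/C)[C@@H](O[Si](C)(C)C(C)(C)C)C/C=C(/C(=O)OC)C[C@@H](OCc3ccc(OC)cc3)[C@@H]12
A4 | alternative 2 | acyclic C5 (Z)-alkenyl iodide with C6 aldehyde and C12 methyl ester | I/C=C(/C)[C@@H](O[Si](C)(C)C(C)(C)C)C/C=C(/C(=O)OC)C[C@@H](OCc1ccc(OC)cc1)[C@H](C=O)C(=C)C(=O)OC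
A5 | alternative 3 | seven-membered diisopropyl dioxasilepine with C4=C5 | CC1=C[C@H](/C=C(/CO[Si](C)(C)C(C)(C)C)C(=O)OC)O[Si](C(C)C)(C(C)C)O[C@H]1C/C=C(/C(=O)OC)CC(OC)OC
A6 | alternative 3 | diisopropylsilylene bis-ether of the C6 vinyl carbinol and the C3 isopropenyl carbinol | C=C[C@H](/C=C(/CO[Si](C)(C)C(C)(C)C)C(=O)OC)O[Si](C(C)C)(C(C)C)O[C@H](C(C)=C)C/C=C(/C(=O)OC)CC(OC)OC
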